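The route assembles the depsidone from a ring-B cyclic carbonate and a ring-A aryne in one cascade. Everything rests on cutting ring A (the formyl/methyl benzene) out of the seven-membered dioxepinone ring as an aryne. The key step exploits three neighbours on ring B (the phthalide ring): the ether oxygen on C-4, the ester oxygen on C-5 and the hydroxymethyl group on C-6. In the precursor the last two are tied as a six-membered cyclic carbonate beside the free 4-OH. The phenoxide adds to a 3-chloroaryne; the aryl anion is then acylated by the carbonate. One operation thus makes the diaryl ether bond and the aryl–carbonyl bond, closes the dioxepinone and frees the CH2OH for the fumarate. Chlorine, which steers the addition, is later exchanged for methyl.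

Key step: step 14

Assumption: the lactol carbon is a hemiacetal centre that epimerises through the ring-opened formyl acid in basic or protic media, so it is set last by crystallisation; the amine enantiomer that crystallises the (R)-lactol salt is chosen by trial, from the lactol configuration of the first crop.

**Ring A (aryne precursor)**

Step 1
Reactants: 1 5-chlororesorcinol
Product: 2 1-chloro-3,5-bis(methoxymethoxy)benzene
Conditions: NaH, MOMCl, DMF, 0 °C → rt
Reagents that add atoms: chloromethyl methyl ether, COCCl
Why: Williamson O-alkylation of both phenoxides should give the bis-MOM ether, whose OMOM groups direct the next metalation.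

Step 2
Reactants: 2 1-chloro-3,5-bis(methoxymethoxy)benzene
Product: 3 4-chloro-2,6-bis(methoxymethoxy)benzaldehyde
Conditions: n-BuLi, TMEDA, THF, −40 °C; DMF; aq. NH4Cl
Reagents that add atoms: N,N-dimethylformamide, CN(C)C=O
Why: Directed ortho-metalation should occur at the C–H flanked by the two chelating OMOM groups (not next to Cl), and formylation of the aryllithium with DMF gives the aldehyde.

Step 3
Reactants: 3 4-chloro-2,6-bis(methoxymethoxy)benzaldehyde
Product: 4 4-chloro-2-hydroxy-6-(methoxymethoxy)benzaldehyde
Conditions: cat. conc. HCl, MeOH, 0 °C → rt, stopped at mono-cleavage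
Reagents that add atoms: none
Why: Acid-catalysed acetal exchange should remove one MOM group of the symmetric substrate, and the hydrogen bond of the freed phenol to the aldehyde slows loss of the second (chelation-controlled mono-deprotection).

Step 4
Reactants: 4 4-chloro-2-hydroxy-6-(methoxymethoxy)benzaldehyde
Product: 6 5-chloro-2-(dimethoxymethyl)-3-(methoxymethoxy)phenyl N-isopropylcarbamate, via phenol acetal 5 (not isolated)
Conditions: HC(OMe)3, MeOH, cat. PPTS, rt; Et3N, evaporate; then i-PrNCO, Et3N, CH2Cl2, rt
Reagents that add atoms: trimethyl orthoformate, COC(OC)OC; isopropyl isocyanate, CC(C)N=C=O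
Why: Acetalisation before carbamoylation should keep the N–H carbamate from closing onto a free aldehyde, and addition of the phenol to the isocyanate gives the carbamate that serves as directing group.

Step 5
Reactants: 6 5-chloro-2-(dimethoxymethyl)-3-(methoxymethoxy)phenyl N-isopropylcarbamate
Product: 8 3-chloro-6-(dimethoxymethyl)-5-(methoxymethoxy)-2-(trimethylsilyl)phenyl N-isopropylcarbamate, via N-TBS carbamate 7 (not isolated)
Conditions: TBSOTf, TMEDA, Et2O, 0 °C → rt; n-BuLi, TMEDA, −78 °C; TMSCl, −78 °C → rt; aq. NH4Cl
Reagents that add atoms: chlorotrimethylsilane, C[Si](C)(C)Cl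
Why: N-Silylation blocks the N–H, and carbamate-directed ortho-lithiation should take place at the only free ortho position, which is also acidified by the neighbouring chlorine; silyl quench at −78 °C precedes any loss of LiCl.

Step 6
Reactants: 8 3-chloro-6-(dimethoxymethyl)-5-(methoxymethoxy)-2-(trimethylsilyl)phenyl N-isopropylcarbamate
Product: 10 3-chloro-6-(dimethoxymethyl)-5-(methoxymethoxy)-2-(trimethylsilyl)phenyl trifluoromethanesulfonate, via silyl phenol 9 (not isolated)
Conditions: DBU, Et2NH, MeCN, 40 °C; then PhNTf2, rt
Reagents that add atoms: N-phenylbis(trifluoromethanesulfonimide), O=S(=O)(N(c1ccccc1)S(=O)(=O)C(F)(F)F)C(F)(F)F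
Why: Base-induced E1cB loss of isopropyl isocyanate (trapped by Et2NH) should give the phenoxide, which is triflated in the same flask to the o-silylaryl triflate without any acid that could protodesilylate.

**Ring B (carbonate phenol)**

Step 7
Reactants: 11 2,4,5-trihydroxybenzaldehyde
Product: 12 6-hydroxy-2,2-diphenyl-1,3-benzodioxole-5-carbaldehyde
Conditions: Ph2CCl2, K2CO3, MeCN, 60 °C
Reagents that add atoms: dichlorodiphenylmethane, ClC(Cl)(c1ccccc1)c1ccccc1
Why: Only the vicinal 4,5-diol can close the five-membered diphenylmethylene ketal, so the chelated 2-OH should stay free (catechol ketalisation).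

Step 8
Reactants: 12 6-hydroxy-2,2-diphenyl-1,3-benzodioxole-5-carbaldehyde
Product: 13 6-(methoxymethoxy)-2,2-diphenyl-1,3-benzodioxole-5-carbaldehyde
Conditions: NaH, MOMCl, DMF, 0 °C → rt
Reagents that add atoms: chloromethyl methyl ether, COCCl
Why: Williamson O-alkylation of the sodium phenoxide should protect the phenol that will later sit ortho to the lactone carbonyl.

Step 9
Reactants: 13 6-(methoxymethoxy)-2,2-diphenyl-1,3-benzodioxole-5-carbaldehyde
Product: 14 6-(methoxymethoxy)-2,2-diphenyl-1,3-benzodioxole-5-carboxylic acid
Conditions: NaClO2, NaH2PO4, 2-methyl-2-butene, t-BuOH–H2O, rt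
Reagents that add atoms: sodium chlorite, [Na+].[O-]Cl=O
Why: Pinnick oxidation should convert the aldehyde to the acid under buffered conditions that spare the MOM ether and the ketal, with the alkene scavenging hypochlorite.

Step 10
Reactants: 14 6-(methoxymethoxy)-2,2-diphenyl-1,3-benzodioxole-5-carboxylic acid
Product: 15 7-(hydroxymethyl)-6-(methoxymethoxy)-2,2-diphenyl-1,3-benzodioxole-5-carboxylic acid
Conditions: n-BuLi/t-BuOK (4 equiv), THF, −78 °C; dry paraformaldehyde, −78 °C → rt; aq. NH4Cl then citric acid to pH 4
Reagents that add atoms: formaldehyde (from paraformaldehyde), C=O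
Why: Superbase metalation of the carboxylate should occur at the most acidic ring C–H, the one between the OMOM and the ketal oxygen, and the aryl metal is hydroxymethylated by formaldehyde (directed metalation of an unprotected benzoic acid).

Step 11
Reactants: 15 7-(hydroxymethyl)-6-(methoxymethoxy)-2,2-diphenyl-1,3-benzodioxole-5-carboxylic acid
Product: 17 racemic 6-(hydroxymethyl)-3-methoxy-7-(methoxymethoxy)-4,5-(diphenylmethylenedioxy)phthalide, via lactol 16 (not isolated)
Conditions: s-BuLi (3.5 equiv), TMEDA, THF, −78 °C; DMF, −78 → 0 °C; aq. NH4Cl then citric acid to pH 4; then MeOH, reflux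
Reagents that add atoms: N,N-dimethylformamide, CN(C)C=O; methanol, CO
Why: Carboxylate-directed ortho-lithiation can only take the last ring C–H; formylation gives the o-formyl acid, which closes to the lactol, and hot methanol converts it to the racemic pseudo-ester (the acetal carbon is formed without control).

Step 12
Reactants: 17 racemic 6-(hydroxymethyl)-3-methoxy-7-(methoxymethoxy)-4,5-(diphenylmethylenedioxy)phthalide
Product: 18 racemic 4,5-dihydroxy-6-(hydroxymethyl)-3-methoxy-7-(methoxymethoxy)phthalide
Conditions: H2 (1 atm), 10% Pd/C, EtOAc, rt
Reagents that add atoms: none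
Why: Hydrogenolysis of the doubly benzylic ketal carbon should free the catechol under neutral conditions that leave the MOM ether and the pseudo-ester alone.

Step 13
Reactants: 18 racemic 4,5-dihydroxy-6-(hydroxymethyl)-3-methoxy-7-(methoxymethoxy)phthalide
Product: 19 racemic 4-hydroxy-3-methoxy-7-(methoxymethoxy)phthalide with O-5 and the 6-CH2O joined as a six-membered cyclic carbonate
Conditions: CDI (1.05 equiv), MeCN, 0 °C → rt
Reagents that add atoms: 1,1'-carbonyldiimidazole, O=C(n1ccnc1)n1ccnc1
Why: CDI should acylate the primary alcohol first and the O-5 phenol then closes the six-membered ring; any five-membered catechol carbonate is a less stable diaryl carbonate that the neighbouring alcohol converts, under imidazole catalysis, into the same aryl alkyl carbonate (carbonylation of a 1,3-diol unit under thermodynamic control).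

**Union and end game**

Step 14
Reactants: 19 racemic carbonate phenol (1.3 equiv); 10 o-silylaryl triflate
Product: 22 racemic chloro depsidone alcohol (ring A: Cl / OMOM / CH(OMe)2; ring B: CH2OH / OMOM / 3-methoxyphthalide), via aryne 20 (not isolated), via aryl caesium adduct 21 (not isolated)
Conditions: CsF (3 equiv), 18-crown-6 (0.2 equiv), THF–MeCN (5:1), 0 °C → rt; aq. NH4Cl
Reagents that add atoms: none
Why: Proposed new method: fluoride frees aryne 20 from 10 and CsF deprotonates the only free OH of 19; the phenoxide adds to the aryne carbon remote from chlorine, and the aryl anion 21, held next to the carbonate, attacks its carbonyl, whose tetrahedral intermediate expels the benzylic alkoxide (proton transfer from unreacted 19 then gives the alcohol). The closest known reaction types are the xanthone synthesis from salicylates and arynes (phenoxide addition then intramolecular acyl substitution) and the insertion of arynes into the N–CO bond of cyclic ureas. The dioxepinone ring closes by 7-exo-trig acyl substitution at the carbonate carbon, and the six-membered carbonate ring opens in the same event. No stereocentre is formed and the racemic acetal carbon is untouched. Three selectivities are needed: the arylated oxygen is fixed because the carbonate cannot migrate to O-4 (that isomer would need a four-atom meta bridge); the orientation on the aryne is fixed by the chlorine, which polarises the aryne so that the nucleophile enters at the distal carbon and the anion sits ortho to Cl; and of the two carbonate C–O bonds only the benzylic one can break, since loss of the aryloxide would leave a meta-bridged nine-membered lactone.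

Step 15
Reactants: 22 racemic chloro depsidone alcohol
Product: 23 racemic methyl depsidone alcohol (ring A: CH3 / OMOM / CH(OMe)2)
Conditions: Me2Zn (3 equiv), Pd(P(t-Bu)3)2 (5 mol%), THF, 50 °C; aq. NH4Cl
Reagents that add atoms: dimethylzinc, C[Zn]C
Why: Negishi cross-coupling of the aryl chloride, activated by the ortho ester carbonyl, should install the methyl group; dimethylzinc tolerates the esters, acetals and (as its zinc alkoxide) the free alcohol.

Step 16
Reactants: 23 racemic methyl depsidone alcohol; 24 fumaryl chloride (5 equiv)
Product: 26 racemic protected fumarate half-ester (CH2O–CO–CH=CH–CO2H with E geometry), via ester acid chloride 25 (not isolated)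
Conditions: 2,6-lutidine, CH2Cl2, −40 → 0 °C (23 added slowly to 24); then THF–aq. phosphate buffer pH 4, 0 °C
Reagents that add atoms: water, O
Why: Acylation of the primary alcohol by an excess of the diacid chloride should stop at the mono-ester, and hydrolysis of the remaining acyl chloride end gives the free half-acid with the E geometry of the reagent (Schotten–Baumann-type acylation).

Step 17
Reactants: 26 racemic protected fumarate half-ester
Product: 27 racemic target (both lactol epimers)
Conditions: 2 M aq. HCl–THF (1:2), 40 °C
Reagents that add atoms: water, O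
Why: Dilute aqueous acid should hydrolyse the dimethyl acetal, the two MOM ethers (each ortho to a carbonyl) and the pseudo-ester (an acetal with a carboxylate leaving group) while the aryl and benzylic esters survive; the lactol forms without control, as the racemate.

Step 18
Reactants: 27 racemic target; 28 N,N-dimethyl-1-phenylethylamine (1.0 equiv of the enantiomer that deposits the (R)-lactol salt)
Product: 29 N,N-dimethyl-1-phenylethylammonium salt of the (R)-lactol target
Conditions: acetone–EtOAc, slurry, 20–35 °C, 48 h; filter
Reagents that add atoms: none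
Why: Crystallisation-induced asymmetric transformation: the lactol epimers interconvert in solution through the ring-opened formyl acid (the pseudo-acid is the most acidic site after the fumaric carboxyl), the less soluble diastereomeric salt crystallises and drains the equilibrium, so the lattice of the amine salt sets the (R) configuration.

Step 19
Reactants: 29 ammonium salt of the (R)-lactol target
Product: 30 target, (R)-lactol
Conditions: 0.5 M aq. HCl / EtOAc, 0 °C; dry; crystallise cold from acetone–heptane
Reagents that add atoms: none
Why: Protonation of the carboxylate at 0 °C touches no bond at the lactol carbon, and cold, acidic, aprotic handling should keep the hemiacetal closed so that the configuration set in step 18 is kept (salt break).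

**Compound list**

1 | 5-chlororesorcinol | Oc1cc(O)cc(Cl)c1 | starting material
2 | 1-chloro-3,5-bis(methoxymethoxy)benzene | COCOc1cc(Cl)cc(OCOC)c1 | intermediate
3 | 4-chloro-2,6-bis(methoxymethoxy)benzaldehyde | COCOc1cc(Cl)cc(OCOC)c1C=O | intermediate
4 | 4-chloro-2-hydroxy-6-(methoxymethoxy)benzaldehyde | COCOc1cc(Cl)cc(O)c1C=O | intermediate
5 | 5-chloro-2-(dimethoxymethyl)-3-(methoxymethoxy)phenol | COCOc1cc(Cl)cc(O)c1C(OC)OC | intermediate
6 | 5-chloro-2-(dimethoxymethyl)-3-(methoxymethoxy)phenyl N-isopropylcarbamate | COCOc1cc(Cl)cc(OC(=O)NC(C)C)c1C(OC)OC | intermediate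
7 | N-(tert-butyldimethylsilyl) derivative of carbamate 6 | COCOc1cc(Cl)cc(OC(=O)N(C(C)C)[Si](C)(C)C(C)(C)C)c1C(OC)OC | intermediate
8 | 3-chloro-6-(dimethoxymethyl)-5-(methoxymethoxy)-2-(trimethylsilyl)phenyl N-isopropylcarbamate | COCOc1cc(Cl)c([Si](C)(C)C)c(OC(=O)NC(C)C)c1C(OC)OC | intermediate
9 | 3-chloro-6-(dimethoxymethyl)-5-(methoxymethoxy)-2-(trimethylsilyl)phenol | COCOc1cc(Cl)c([Si](C)(C)C)c(O)c1C(OC)OC | intermediate
10 | 3-chloro-6-(dimethoxymethyl)-5-(methoxymethoxy)-2-(trimethylsilyl)phenyl trifluoromethanesulfonate | COCOc1cc(Cl)c([Si](C)(C)C)c(OS(=O)(=O)C(F)(F)F)c1C(OC)OC | intermediate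
11 | 2,4,5-trihydroxybenzaldehyde | O=Cc1cc(O)c(O)cc1O | starting material
12 | 6-hydroxy-2,2-diphenyl-1,3-benzodioxole-5-carbaldehyde | O=Cc1cc2OC(c3ccccc3)(c3ccccc3)Oc2cc1O | intermediate
13 | 6-(methoxymethoxy)-2,2-diphenyl-1,3-benzodioxole-5-carbaldehyde | O=Cc1cc2OC(c3ccccc3)(c3ccccc3)Oc2cc1OCOC | intermediate
14 | 6-(methoxymethoxy)-2,2-diphenyl-1,3-benzodioxole-5-carboxylic acid | OC(=O)c1cc2OC(c3ccccc3)(c3ccccc3)Oc2cc1OCOC | intermediate
15 | 7-(hydroxymethyl)-6-(methoxymethoxy)-2,2-diphenyl-1,3-benzodioxole-5-carboxylic acid | OC(=O)c1cc2OC(c3ccccc3)(c3ccccc3)Oc2c(CO)c1OCOC | intermediate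
16 | racemic 3-hydroxy-6-(hydroxymethyl)-7-(methoxymethoxy)-4,5-(diphenylmethylenedioxy)phthalide (lactol) | OC1OC(=O)c2c(OCOC)c(CO)c3OC(c4ccccc4)(c4ccccc4)Oc3c12 | intermediate
17 | racemic 6-(hydroxymethyl)-3-methoxy-7-(methoxymethoxy)-4,5-(diphenylmethylenedioxy)phthalide | COC1OC(=O)c2c(OCOC)c(CO)c3OC(c4ccccc4)(c4ccccc4)Oc3c12 | intermediate
18 | racemic 4,5-dihydroxy-6-(hydroxymethyl)-3-methoxy-7-(methoxymethoxy)phthalide | COC1OC(=O)c2c(OCOC)c(CO)c(O)c(O)c12 | intermediate
19 | racemic 4-hydroxy-3-methoxy-7-(methoxymethoxy)phthalide 5-O,6-CH2O cyclic carbonate | COC1OC(=O)c2c(OCOC)c3COC(=O)Oc3c(O)c12 | intermediate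
20 | 3-chloro-6-(dimethoxymethyl)-5-(methoxymethoxy)benzyne | COC(OC)C1=C(OCOC)C=C(Cl)C#C1 | intermediate
21 | racemic aryl caesium adduct (diaryl ether with the carbanion between O and Cl; carbonate intact) | [Cs+].COC1OC(=O)c2c(OCOC)c3COC(=O)Oc3c(Oc3c(C(OC)OC)c(OCOC)cc(Cl)[c-]3)c12 | intermediate
22 | racemic chloro depsidone alcohol | Clc1cc(OCOC)c(C(OC)OC)c2c1C(=O)Oc1c(CO)c(OCOC)c3c(c1O2)C(OC)OC3=O | intermediate
23 | racemic methyl depsidone alcohol | Cc1cc(OCOC)c(C(OC)OC)c2c1C(=O)Oc1c(CO)c(OCOC)c3c(c1O2)C(OC)OC3=O | intermediate
24 | fumaryl chloride | ClC(=O)/C=C/C(=O)Cl | starting material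
25 | racemic ester acid chloride of 23 | Cc1cc(OCOC)c(C(OC)OC)c2c1C(=O)Oc1c(COC(=O)/C=C/C(=O)Cl)c(OCOC)c3c(c1O2)C(OC)OC3=O | intermediate
26 | racemic protected (E)-fumarate half-ester | Cc1cc(OCOC)c(C(OC)OC)c2c1C(=O)Oc1c(COC(=O)/C=C/C(=O)O)c(OCOC)c3c(c1O2)C(OC)OC3=O | intermediate
27 | racemic target (lactol epimers) | Cc1cc(O)c(C=O)c2c1C(=O)Oc1c(COC(=O)/C=C/C(=O)O)c(O)c3c(c1O2)C(O)OC3=O | intermediate
28 | N,N-dimethyl-1-phenylethylamine (one enantiomer, drawn here and in 29 without its configuration) | CC(N(C)C)c1ccccc1 | starting material
29 | N,N-dimethyl-1-phenylethylammonium salt of the (R)-lactol target | Cc1cc(O)c(C=O)c2c1C(=O)Oc1c(COC(=O)/C=C/C(=O)[O-])c(O)c3c(c1O2)[C@H](O)OC3=O.CC([NH+](C)C)c1ccccc1 | intermediate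
30 | target, (R)-lactol (E)-fumarate half-ester | Cc1cc(O)c(C=O)c2c1C(=O)Oc1c(COC(=O)/C=C/C(=O)O)c(O)c3c(c1O2)[C@H](O)OC3=O | target

**Count and risks**

Total step count: 19. Longest linear sequence: 13 steps (steps 7–19, from 11).

Steps most likely to fail:

Step 14 (bears the label). The aryl anion may be protonated, or may lose chloride, faster than it closes the seven-membered ring, so that only O-arylation is seen. The fallback uses known chemistry, sets out from 19 and 10, and comes back at 22. The O-arylation is run on purpose under protic aryne conditions (CsF, MeCN, rt), a known phenol arylation, to give the diaryl ether F1 with the carbonate intact. F1 is then deprotonated with LiTMP in THF at −78 °C at the ring C–H between chlorine and the aryloxy oxygen. The aryllithium is stable at this temperature and closes onto the carbonate in a remote anionic Fries-type acyl transfer to give 22.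

Step 17. Once the phenol next to the benzylic ester is unmasked, acid may ionise the o-hydroxybenzyl C–O bond and strip the fumarate, or the pseudo-ester may resist hydrolysis under conditions mild enough for the ester. The fallback sets out from 23 and comes back at 27. Compound 23 is first deprotected with 2 M aq. HCl–THF to racemic salazinic acid F2. F2 is then heated with a large excess of fumaric acid in dioxane at 90 °C. The o-hydroxybenzyl alcohol is esterified at the benzylic carbon by way of its o-quinone methide, and the excess diacid keeps the product at the half-ester stage.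

Step 18. The salt may oil out or crystallise as a solid solution. The fallback sets out from 27 and comes back at 30; it makes no new compound (F0). The enantiomers of 27 are separated by preparative chromatography on a chiral stationary phase with an acidic, aprotic eluent at low temperature. The unwanted fraction is re-equilibrated with a trace of triethylamine, re-acidified and recycled.

Further compounds
F1 | step 14 | racemic diaryl ether from 19 and aryne 20 (ring A C–H between O and Cl; cyclic carbonate intact) | COC1OC(=O)c2c(OCOC)c3COC(=O)Oc3c(Oc3cc(Cl)cc(OCOC)c3C(OC)OC)c12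
F2 | step 17 | racemic salazinic acid | Cc1cc(O)c(C=O)c2c1C(=O)Oc1c(CO)c(O)c3c(c1O2)C(O)OC3=O
F0 | step 18 | none | none
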